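**Retrosynthetic overview**
1. Numbering: N4; pyrrolidine N4–C3–C2–C1–C9a; azepane N4–C5–C6–C7–C8–C9–C9a; cyclopentane C9a–C12–C11–C10–C9; fused lactone O–C14(=O)–C13(Me)(OH) on C11/C12; ethyl C16–C17 on C10; side-chain lactone C18–C21 on C3.
2. The side-chain lactone comes last, from a C3 aldehyde by chelation-controlled 2-(ethoxycarbonyl)allyl addition, lactonisation and hydrogenation; the azepane is closed before that by N4–C5 alkylation.
3. The fused hydroxy lactone is annulated onto a C12 ketone: ethyl by conjugate addition to the C10=C11 enone, C11–O by bromide displacement with inversion, C12=C13 by intramolecular Horner–Wadsworth–Emmons reaction, then hydrogenation, C13 oxygenation and convex-face C-methylation.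
4. The cyclopentanone (C9a, C12, C11, C10, C9) with its aza-quaternary spiro carbon arises from a cyclobutanol (C12, C9, C10, C11) by 1,2-shift of C9 from C12 to C9a. The enabling feature is that C9a, the atom shared by pyrrolidine, azepane and cyclopentane, bears N4 and can therefore be an N-acyliminium carbon, and that its neighbour C12 can carry the carbinol (then ketone) oxygen that later serves the lactone annulation.
5. Fragments: (R)-2-(4-chlorobutyl)cyclobutanone (SAMP alkylation of cyclobutanone) and a lithiated N-Boc-2-pyrroline from (S)-pyroglutaminol. Ring order: pyrrolidine (chiral pool), cyclopentane (ring expansion, spiro), fused lactone, azepane, side-chain lactone.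

Key step: step 7

Assumption: the SAMP-hydrazone alkylation of cyclobutanone is taken to follow the usual sense of induction of cycloalkanone SAMP hydrazones (SAMP gives the (R)-2-alkyl ketone); if the sense is opposite, the enantiomeric auxiliary RAMP is used.

**Route**

Step 1
Reactants: 1 cyclobutanone; 2 SAMP, (S)-1-amino-2-(methoxymethyl)pyrrolidine
Product: 3 cyclobutanone SAMP hydrazone
Conditions: neat, 60 °C, then high vacuum
Reagents that add atoms: none
Why: Hydrazone condensation of an unhindered ketone with the chiral hydrazine; no ring stereocenter is formed and the auxiliary is in place for the alkylation.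

Step 2
Reactants: 3 cyclobutanone SAMP hydrazone; 4 1-chloro-4-iodobutane
Product: 6 SAMP hydrazone of (R)-2-(4-chlorobutyl)cyclobutanone, via lithium azaenolate 5 (not isolated)
Conditions: LiN(i-Pr)2, THF, 0 °C; then 4, −95 → −78 °C
Reagents that add atoms: none
Why: Asymmetric α-alkylation of a SAMP-hydrazone azaenolate, in which lithium is chelated by the methoxymethyl group and the iodide end of 4 (far more reactive than the chloride end) is attacked from the open face of the azaenolate, which sets the future C9.

Step 3
Reactants: 6 SAMP hydrazone of (R)-2-(4-chlorobutyl)cyclobutanone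
Product: 7 (R)-2-(4-chlorobutyl)cyclobutan-1-one
Conditions: sat. aq. oxalic acid, Et2O, rt
Reagents that add atoms: water, O
Why: Two-phase acidic hydrazone hydrolysis, mild enough that the α-branched cyclobutanone should be released without epimerisation at C9.

Step 4
Reactants: 8 (S)-5-(hydroxymethyl)pyrrolidin-2-one
Product: 9 (S)-5-[(tert-butyldimethylsilyloxy)methyl]pyrrolidin-2-one
Conditions: TBSCl, imidazole, DMF, rt
Reagents that add atoms: tert-butyldimethylsilyl chloride, CC(C)(C)[Si](C)(C)Cl
Why: Standard silylation of the primary alcohol; the C3 stereocenter comes from the chiral pool and is untouched.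

Step 5
Reactants: 9 (S)-5-[(tert-butyldimethylsilyloxy)methyl]pyrrolidin-2-one
Product: 10 tert-butyl (S)-2-[(tert-butyldimethylsilyloxy)methyl]-5-oxopyrrolidine-1-carboxylate
Conditions: Boc2O, DMAP (cat.), Et3N, CH2Cl2, rt
Reagents that add atoms: di-tert-butyl dicarbonate, CC(C)(C)OC(=O)OC(=O)OC(C)(C)C
Why: DMAP-catalysed N-carbamoylation of the lactam, which activates the lactam carbonyl for partial reduction and later directs the vinylic lithiation.

Step 6
Reactants: 10 tert-butyl (S)-2-[(tert-butyldimethylsilyloxy)methyl]-5-oxopyrrolidine-1-carboxylate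
Product: 13 tert-butyl (S)-2-[(tert-butyldimethylsilyloxy)methyl]-2,3-dihydro-1H-pyrrole-1-carboxylate, via hemiaminal lithium alkoxide 11 (not isolated), via hemiaminal trifluoroacetate 12 (not isolated)
Conditions: LiBHEt3, toluene, −78 °C; then DIPEA, DMAP (cat.), TFAA, −78 °C → rt
Reagents that add atoms: none
Why: Partial reduction of the imide-like N-Boc lactam carbonyl to the hemiaminal, then trifluoroacetylation and base-induced elimination through the N-acyliminium ion, the usual route to endocyclic ene-carbamates; C3 is not affected.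

Step 7
Reactants: 13 tert-butyl (S)-2-[(tert-butyldimethylsilyloxy)methyl]-2,3-dihydro-1H-pyrrole-1-carboxylate; 7 (R)-2-(4-chlorobutyl)cyclobutan-1-one
Product: 16 tert-butyl (2S,5R,9R)-2-[(tert-butyldimethylsilyloxy)methyl]-9-(4-chlorobutyl)-6-oxo-1-azaspiro[4.4]nonane-1-carboxylate (spiro carbon = C9a, ketone = C12), via vinyllithium 14 (not isolated), via cyclobutanol 15 (not isolated)
Conditions: s-BuLi, TMEDA, THF, −78 °C; 7, −78 °C; then TFA, CH2Cl2, −78 → 0 °C
Reagents that add atoms: none
Why: Carbamate-directed vinylic lithiation of 13 gives 14, which adds to the strained, weakly enolisable carbonyl of 7 anti to the 2-(4-chlorobutyl) group, so that in 15 the hydroxyl is cis and the pyrroline carbon (future C9a) trans to that chain; dilute TFA at or below 0 °C then protonates the ene-carbamate at C1 (faster than it cleaves the carbamate) to an N-acyliminium ion, and C9 shifts suprafacially from C12 to the electron-poor C9a, driven by release of cyclobutane strain and formation of the C12 carbonyl. The closest known reaction type is the acid-promoted semipinacol (acyliminium, α-iminol-type) ring expansion of 2-(1-hydroxycyclobutyl) N-acyl enamines to 1-azaspirocyclic cyclopentanones, here telescoped with the fragment union. The cyclopentanone (C9a, C12, C11, C10, C9) is not closed by a cyclisation but arises from the cyclobutane (C12, C9, C10, C11) by insertion of C9a into the C12–C9 bond, a one-carbon expansion by 1,2-alkyl shift. C9 migrates with retention, and C9a, the only new stereocenter, is set stereospecifically by the carbinol configuration at C12: in the reactive conformer the small hydroxyl lies next to the N-Boc group (least allylic strain, O–H···O=C contact) and C9 stands perpendicular to the iminium plane, which places N4 and the chlorobutyl chain on the same face of the new ring, as the azepane closure needs. The step needs C9 to migrate in preference to C11 and the nucleophile to add anti to the chain; the first is secured by the higher migratory aptitude of the secondary, chain-bearing carbon over the ring CH2, the second by the single α-substituent of the puckered cyclobutanone. The chiral-pool C3 stereocenter is remote from the reacting face and is not expected to override this relay.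

Step 8
Reactants: 16 N-Boc azaspiro ketone
Product: 17 tert-butyl (2S,5R,9R)-2-[(tert-butyldimethylsilyloxy)methyl]-9-(4-chlorobutyl)-6-oxo-1-azaspiro[4.4]non-7-ene-1-carboxylate (C10=C11 enone)
Conditions: IBX, DMSO–toluene, 70 °C
Reagents that add atoms: none
Why: IBX-mediated α,β-dehydrogenation of a ketone through its enol, regiospecific because C11 is the only enolisable position (C9a is quaternary); no base is present, so C9 is safe.

Step 9
Reactants: 17 enone
Product: 19 bromo ketone (ethyl at C10 trans to the C9 chain, bromine at C11 trans to ethyl), via trimethylsilyl enol ether 18 (not isolated)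
Conditions: EtMgBr, CuBr·SMe2 (cat.), TMSCl, THF, −78 °C; then NBS, −78 → 0 °C
Reagents that add atoms: ethylmagnesium bromide, CC[Mg]Br; N-bromosuccinimide, O=C1CCC(=O)N1Br
Why: Copper-catalysed, TMSCl-accelerated 1,4-addition of the Grignard reagent with ethyl entering C10 anti to the adjacent C9 side chain, then bromination of the silyl enol ether anti to the new ethyl group, which puts the leaving group at C11 on the face the lactone oxygen must not occupy.

Step 10
Reactants: 19 bromo ketone; 20 diethylphosphonoacetic acid
Product: 22 butenolide (C11–O cis to the C10 ethyl, C12=C13), via phosphonoacetate ester 21 (not isolated)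
Conditions: Cs2CO3, DMF, 0 °C → rt
Reagents that add atoms: none
Why: SN2 displacement of the activated α-bromo ketone by the caesium carboxylate with inversion sets C11–O cis to ethyl, and the tethered phosphonate closes the ring by intramolecular Horner–Wadsworth–Emmons olefination of the C12 ketone.

Step 11
Reactants: 22 butenolide
Product: 23 cis-fused saturated lactone
Conditions: H2 (1 atm), Rh/Al2O3 (5% rhodium on alumina), EtOAc, rt
Reagents that add atoms: none
Why: Heterogeneous hydrogenation from the convex face of the butenolide, the face of the C11 hydrogen, sets C12 and gives the only strain-free (cis-fused) bicyclic lactone; rhodium is chosen to avoid hydrogenolysis of the allylic C11–O bond and of the C–Cl bond.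

Step 12
Reactants: 23 cis-fused saturated lactone
Product: 26 α-silyloxy lactone (C13–OTBS), via lithium enolate 24 (not isolated), via silyl ketene acetal 25 (not isolated)
Conditions: LiN(i-Pr)2, THF, −78 °C; TBSCl, HMPA, −78 °C → rt; then mCPBA, NaHCO3, CH2Cl2, −20 °C
Reagents that add atoms: tert-butyldimethylsilyl chloride, CC(C)(C)[Si](C)(C)Cl; 3-chloroperbenzoic acid, OOC(=O)c1cccc(Cl)c1
Why: Rubottom oxidation of the lactone silyl ketene acetal, with epoxidation of the electron-rich acetal and silyl migration to the new oxygen, installs the C13 oxygen already protected; the C13 configuration formed here does not matter because C13 is planarised again in step 13.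

Step 13
Reactants: 26 α-silyloxy lactone
Product: 28 C13-methylated lactone (methyl exo, silyloxy endo), via lithium enolate 27 (not isolated)
Conditions: LiN(i-Pr)2, THF, −78 °C; MeI, −78 → −40 °C
Reagents that add atoms: iodomethane, CI
Why: Alkylation of the α-silyloxy lactone enolate on the convex face of the cis-fused bicycle, anti to the C12–C9a bond, puts methyl exo and oxygen endo and so sets the C13 quaternary center as in the target; it is done while N4 is still a carbamate that MeI cannot quaternise.

Step 14
Reactants: 28 C13-methylated lactone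
Product: 30 tricyclic amino alcohol (azepane closed, C18–OH free, C13–OTBS kept), via amino alcohol 29 (not isolated)
Conditions: HCl (3 M in MeOH), 0 °C → rt; then K2CO3, NaI (cat.), MeCN, 70 °C
Reagents that add atoms: none
Why: Acidic methanolysis removes the Boc group and the primary silyl ether (the hindered tertiary silyl ether should survive), and the secondary amine then closes the azepane by iodide-catalysed intramolecular N-alkylation (7-exo-tet), helped by the cis relation of N4 and the C9 chain from step 7; lactam formation with C14 is not expected because N4 and C13 are trans on the cyclopentane.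

Step 15
Reactants: 30 tricyclic amino alcohol
Product: 31 C3 aldehyde
Conditions: (COCl)2, DMSO, CH2Cl2, −78 °C; Et3N, −78 → −20 °C
Reagents that add atoms: none
Why: Swern oxidation of the primary alcohol to the α-amino aldehyde at low temperature, compatible with the tertiary amine and chosen to limit epimerisation at C3; the aldehyde is used at once.

Step 16
Reactants: 31 C3 aldehyde; 32 ethyl 2-(bromomethyl)acrylate
Product: 34 α-methylene-γ-butyrolactone (C18 as in the target), via hydroxy ester 33 (not isolated)
Conditions: In powder, THF–H2O (1:1), rt; then p-TsOH·H2O, CH2Cl2, rt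
Reagents that add atoms: none
Why: Barbier-type addition of the 2-(ethoxycarbonyl)allyl indium reagent in aqueous THF, expected to follow the Cram chelate model (indium bridging N4 and the aldehyde oxygen, attack past the C3 hydrogen) to the syn amino alcohol, followed by acid-catalysed lactonisation.

Step 17
Reactants: 34 α-methylene-γ-butyrolactone
Product: 35 C13-O-TBS ether of the target
Conditions: H2 (1 atm), Pd/C (10% palladium on carbon), EtOAc, rt
Reagents that add atoms: none
Why: Hydrogenation of the exocyclic alkene from the lactone face opposite the bulky C18 substituent should give the cis-2,4-disubstituted lactone and so set C20.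

Step 18
Reactants: 35 C13-O-TBS ether of the target
Product: 36 CNP0260919.3
Conditions: HF·pyridine, THF, 0 °C → rt
Reagents that add atoms: none
Why: Fluoride cleavage of the tertiary silyl ether under buffered, non-basic conditions that should neither epimerise C20 nor open the lactones.

**Compound list**
1 | cyclobutanone | O=C1CCC1 | starting material
2 | SAMP, (S)-1-amino-2-(methoxymethyl)pyrrolidine | COC[C@@H]1CCCN1N | starting material
3 | cyclobutanone SAMP hydrazone | COC[C@@H]1CCCN1N=C1CCC1 | intermediate
4 | 1-chloro-4-iodobutane | ClCCCCI | starting material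
5 | lithium azaenolate of 3 (not isolated) | COC[C@@H]1CCCN1N([Li])C1=CCC1 | intermediate
6 | SAMP hydrazone of (R)-2-(4-chlorobutyl)cyclobutanone | COC[C@@H]1CCCN1N=C1CC[C@H]1CCCCCl | intermediate
7 | (R)-2-(4-chlorobutyl)cyclobutan-1-one | O=C1CC[C@H]1CCCCCl | intermediate
8 | (S)-5-(hydroxymethyl)pyrrolidin-2-one | O=C1CC[C@@H](CO)N1 | starting material
9 | (S)-5-[(tert-butyldimethylsilyloxy)methyl]pyrrolidin-2-one | O=C1CC[C@@H](CO[Si](C)(C)C(C)(C)C)N1 | intermediate
10 | tert-butyl (S)-2-[(tert-butyldimethylsilyloxy)methyl]-5-oxopyrrolidine-1-carboxylate | O=C1CC[C@@H](CO[Si](C)(C)C(C)(C)C)N1C(=O)OC(C)(C)C | intermediate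
11 | lithium alkoxide of the 5-hydroxy-pyrrolidine carbamate (hemiaminal, epimers at the carbinol carbon, not isolated) | [Li]OC1CC[C@@H](CO[Si](C)(C)C(C)(C)C)N1C(=O)OC(C)(C)C | intermediate
12 | O-trifluoroacetate of the hemiaminal (not isolated) | O=C(OC1CC[C@@H](CO[Si](C)(C)C(C)(C)C)N1C(=O)OC(C)(C)C)C(F)(F)F | intermediate
13 | tert-butyl (S)-2-[(tert-butyldimethylsilyloxy)methyl]-2,3-dihydro-1H-pyrrole-1-carboxylate | C1=CC[C@@H](CO[Si](C)(C)C(C)(C)C)N1C(=O)OC(C)(C)C | intermediate
14 | 5-lithio derivative of 13 (not isolated) | [Li]C1=CC[C@@H](CO[Si](C)(C)C(C)(C)C)N1C(=O)OC(C)(C)C | intermediate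
15 | 5-[2-(4-chlorobutyl)-1-hydroxycyclobutyl] derivative of 13, hydroxyl cis to the chlorobutyl chain (not isolated) | O[C@@]1(C2=CC[C@@H](CO[Si](C)(C)C(C)(C)C)N2C(=O)OC(C)(C)C)CC[C@H]1CCCCCl | intermediate
16 | tert-butyl (2S,5R,9R)-2-[(tert-butyldimethylsilyloxy)methyl]-9-(4-chlorobutyl)-6-oxo-1-azaspiro[4.4]nonane-1-carboxylate | O=C1CC[C@@H](CCCCCl)[C@]12CC[C@@H](CO[Si](C)(C)C(C)(C)C)N2C(=O)OC(C)(C)C | intermediate
17 | the 7-ene of 16 (C10=C11 enone) | O=C1C=C[C@@H](CCCCCl)[C@]12CC[C@@H](CO[Si](C)(C)C(C)(C)C)N2C(=O)OC(C)(C)C | intermediate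
18 | trimethylsilyl enol ether of the C10-ethyl ketone (not isolated) | C[Si](C)(C)OC1=C[C@H](CC)[C@@H](CCCCCl)[C@]12CC[C@@H](CO[Si](C)(C)C(C)(C)C)N2C(=O)OC(C)(C)C | intermediate
19 | C10-ethyl, C11-bromo ketone (ethyl trans to the C9 chain, bromine trans to ethyl) | O=C1[C@@H](Br)[C@H](CC)[C@@H](CCCCCl)[C@]12CC[C@@H](CO[Si](C)(C)C(C)(C)C)N2C(=O)OC(C)(C)C | intermediate
20 | diethylphosphonoacetic acid | OC(=O)CP(=O)(OCC)OCC | starting material
21 | C11 diethylphosphonoacetate ester of the ketone, oxygen cis to ethyl (not isolated) | O=C1[C@H](OC(=O)CP(=O)(OCC)OCC)[C@H](CC)[C@@H](CCCCCl)[C@]12CC[C@@H](CO[Si](C)(C)C(C)(C)C)N2C(=O)OC(C)(C)C | intermediate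
22 | fused butenolide (C12=C13) | O=C1C=C2[C@H](O1)[C@H](CC)[C@@H](CCCCCl)[C@]23CC[C@@H](CO[Si](C)(C)C(C)(C)C)N3C(=O)OC(C)(C)C | intermediate
23 | cis-fused saturated lactone | O=C1C[C@@H]2[C@H](O1)[C@H](CC)[C@@H](CCCCCl)[C@]23CC[C@@H](CO[Si](C)(C)C(C)(C)C)N3C(=O)OC(C)(C)C | intermediate
24 | lithium enolate of 23 (not isolated) | [Li]OC1=C[C@@H]2[C@H](O1)[C@H](CC)[C@@H](CCCCCl)[C@]23CC[C@@H](CO[Si](C)(C)C(C)(C)C)N3C(=O)OC(C)(C)C | intermediate
25 | tert-butyldimethylsilyl ketene acetal of 23 (not isolated) | CC(C)(C)[Si](C)(C)OC1=C[C@@H]2[C@H](O1)[C@H](CC)[C@@H](CCCCCl)[C@]23CC[C@@H](CO[Si](C)(C)C(C)(C)C)N3C(=O)OC(C)(C)C | intermediate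
26 | C13-silyloxy lactone (drawn with the silyloxy group exo) | O=C1[C@H](O[Si](C)(C)C(C)(C)C)[C@@H]2[C@H](O1)[C@H](CC)[C@@H](CCCCCl)[C@]23CC[C@@H](CO[Si](C)(C)C(C)(C)C)N3C(=O)OC(C)(C)C | intermediate
27 | lithium enolate of 26 (not isolated) | [Li]OC1=C(O[Si](C)(C)C(C)(C)C)[C@@H]2[C@H](O1)[C@H](CC)[C@@H](CCCCCl)[C@]23CC[C@@H](CO[Si](C)(C)C(C)(C)C)N3C(=O)OC(C)(C)C | intermediate
28 | C13-methyl, C13-silyloxy lactone (methyl exo) | O=C1[C@@](C)(O[Si](C)(C)C(C)(C)C)[C@@H]2[C@H](O1)[C@H](CC)[C@@H](CCCCCl)[C@]23CC[C@@H](CO[Si](C)(C)C(C)(C)C)N3C(=O)OC(C)(C)C | intermediate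
29 | secondary amine with free primary alcohol and chlorobutyl chain (not isolated) | O=C1[C@@](C)(O[Si](C)(C)C(C)(C)C)[C@@H]2[C@H](O1)[C@H](CC)[C@@H](CCCCCl)[C@]23CC[C@@H](CO)N3 | intermediate
30 | tricyclic amino alcohol (C3–CH2OH, C13–OTBS) | CC[C@H]1[C@H]2OC(=O)[C@@](C)(O[Si](C)(C)C(C)(C)C)[C@H]2[C@]23CC[C@@H](CO)N2CCCC[C@H]13 | intermediate
31 | tricyclic C3 aldehyde | CC[C@H]1[C@H]2OC(=O)[C@@](C)(O[Si](C)(C)C(C)(C)C)[C@H]2[C@]23CC[C@@H](C=O)N2CCCC[C@H]13 | intermediate
32 | ethyl 2-(bromomethyl)acrylate | C=C(CBr)C(=O)OCC | starting material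
33 | C18 hydroxy ester, syn to N4 (not isolated) | CC[C@H]1[C@H]2OC(=O)[C@@](C)(O[Si](C)(C)C(C)(C)C)[C@H]2[C@]23CC[C@@H]([C@@H](O)CC(=C)C(=O)OCC)N2CCCC[C@H]13 | intermediate
34 | α-methylene-γ-butyrolactone | CC[C@H]1[C@H]2OC(=O)[C@@](C)(O[Si](C)(C)C(C)(C)C)[C@H]2[C@]23CC[C@@H]([C@@H]4CC(=C)C(=O)O4)N2CCCC[C@H]13 | intermediate
35 | C13-O-TBS ether of the target | CC[C@H]1[C@H]2OC(=O)[C@@](C)(O[Si](C)(C)C(C)(C)C)[C@H]2[C@]23CC[C@@H]([C@@H]4C[C@H](C)C(=O)O4)N2CCCC[C@H]13 | intermediate
36 | CNP0260919.3 | CC[C@H]1[C@H]2OC(=O)[C@@](C)(O)[C@H]2[C@]23CC[C@@H]([C@@H]4C[C@H](C)C(=O)O4)N2CCCC[C@H]13 | target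

**Step count and risks**
Total step count: 18. Longest linear sequence: 15 steps (steps 1–3 or 4–6, then 7–18).

Three steps most likely to fail:

Step 7. It may fail through poor facial selectivity in the addition of 14 to 7, through competing migration of the ring CH2 (C11), or through acid-induced loss of the Boc group before the shift. The fallback sets out from 13 and 7 and separates the events. The adduct is quenched cold with aqueous NH4Cl and cyclobutanol 15 is isolated on triethylamine-deactivated silica. The Boc group is removed with TMSOTf and 2,6-lutidine in CH2Cl2 followed by methanol, and the enamine tautomerises to the cyclic α-hydroxy imine, hydroxy pyrroline F1. Heating F1 in toluene at 110 °C should bring about the neutral α-iminol rearrangement through a hydrogen-bonded O–H···N five-membered transition state, again with migration of C9 and release of ring strain, to the NH spiro aminoketone F2. Carbamoylation of F2 with Boc2O (neat, 50 °C) comes back to the route at 16.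

Step 10. It may fail through base-induced epimerisation at C11 or elimination of HBr competing with the displacement, so that the C11 configuration is lost. The fallback sets out from 17. The silyl enol ether 18 from the conjugate addition is oxidised under Rubottom conditions (mCPBA, NaHCO3, CH2Cl2, −20 °C; then citric acid in MeOH) to hydroxy ketone F3, with the hydroxyl trans to ethyl. Mitsunobu esterification of F3 with 20 (PPh3, DIAD, THF, 0 °C) inverts C11 and gives ester 21, which is closed under Masamune–Roush conditions (LiCl, DIPEA, MeCN) and comes back to the route at 22.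

Step 16. It may fail through poor facial selectivity at C18 (chelated against Felkin–Anh addition), which the hydrogenation of step 17 cannot correct. The fallback sets out from 31, sets C18 by reduction instead of addition and takes C20 from the chiral pool. Pinnick oxidation (NaClO2, NaH2PO4, 2-methyl-2-butene) gives amino acid F4, and EDC-mediated coupling with ethanethiol gives thioester F5. Fukuyama coupling (PdCl2(PPh3)2 cat., toluene) with zinc reagent F6, made from commercial methyl (R)-3-bromo-2-methylpropanoate and zinc dust in DMA, gives γ-keto ester F7. LiBH(s-Bu)3 in THF at −78 °C should reduce the ketone in the Felkin–Anh sense (hydride anti to N4) to hydroxy ester F8, which lactonises with p-TsOH and comes back to the route at 35, so that step 17 is not needed.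

**Further compounds**
F1 | step 7 | 2-[2-(4-chlorobutyl)-1-hydroxycyclobutyl]-1-pyrroline bearing the C3 silyloxymethyl group (hydroxy pyrroline) | O[C@@]1(C2=N[C@H](CO[Si](C)(C)C(C)(C)C)CC2)CC[C@H]1CCCCCl
F2 | step 7 | NH spiro aminoketone (16 without the Boc group) | O=C1CC[C@@H](CCCCCl)[C@]12CC[C@@H](CO[Si](C)(C)C(C)(C)C)N2
F3 | step 10 | C11 hydroxy ketone, hydroxyl trans to the C10 ethyl | O=C1[C@@H](O)[C@H](CC)[C@@H](CCCCCl)[C@]12CC[C@@H](CO[Si](C)(C)C(C)(C)C)N2C(=O)OC(C)(C)C
F4 | step 16 | tricyclic C3 carboxylic acid | CC[C@H]1[C@H]2OC(=O)[C@@](C)(O[Si](C)(C)C(C)(C)C)[C@H]2[C@]23CC[C@@H](C(O)=O)N2CCCC[C@H]13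
F5 | step 16 | S-ethyl thioester of F4 | CC[C@H]1[C@H]2OC(=O)[C@@](C)(O[Si](C)(C)C(C)(C)C)[C@H]2[C@]23CC[C@@H](C(=O)SCC)N2CCCC[C@H]13
F6 | step 16 | [(R)-3-methoxy-2-methyl-3-oxopropyl]zinc bromide | Br[Zn]C[C@H](C)C(=O)OC
F7 | step 16 | C18 γ-keto methyl ester | CC[C@H]1[C@H]2OC(=O)[C@@](C)(O[Si](C)(C)C(C)(C)C)[C@H]2[C@]23CC[C@@H](C(=O)C[C@H](C)C(=O)OC)N2CCCC[C@H]13
F8 | step 16 | C18 γ-hydroxy methyl ester, syn to N4 | CC[C@H]1[C@H]2OC(=O)[C@@](C)(O[Si](C)(C)C(C)(C)C)[C@H]2[C@]23CC[C@@H]([C@@H](O)C[C@H](C)C(=O)OC)N2CCCC[C@H]13
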